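**Retrosynthetic overview**

- The target is opened at its four phenols to the tetrabenzyl ether 22, so the last step is a hydrogenolysis.
- The strategy rests on the ortho-hydroxyaryl ketone of ring B: the acetyl group on C5' sits next to the hydroxyl on C4' (ring B also carries the CH2 bridge on C1', OH on C2', methyl on C3', OH on C6'). This pair is the formal adduct of a C4'–C5' aryne and acetate, so 22 is traced back to silyl triflate 19 (SiMe3 on C5', OTf on C4') and CsOAc.
- 19 is cut at the bridge CH2–C5 bond of ring A: Friedel–Crafts benzylation of ring A ketone 6 by ring B benzylic alcohol 18. All organolithium chemistry on ring B is therefore finished before the butanoyl ketone is present.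
- 18 and 6 both come from 2-methylphloroglucinol. For 18: formylation (the CHO carbon becomes the bridge), O4' set apart from O2'/O6' by a temporary MOM group, bromination at C5', reduction, then retro-Brook silyl shift and triflation. For 6: C-acylation, 4-O-methylation, benzylation.
- No ring is built: both benzene rings are those of 2-methylphloroglucinol, and the target has no stereocentre.

Key step: step 13

Remark: ring A is numbered from the carbon bearing the butanoyl group (C2 and C6 oxygen, C3 methyl, C4 methoxy, C5 bridge); ring B, primed, is numbered from the carbon bearing the bridge carbon.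
Remark: anhydrous CsOAc (20) is taken as the commercial salt form of acetic acid, so that the key step contains no proton source.

**Route**

Step 1
Reactants: 1 2-methylbenzene-1,3,5-triol (2-methylphloroglucinol); 2 butanoyl chloride
Product: 3 1-(2,4,6-trihydroxy-3-methylphenyl)butan-1-one
Conditions: AlCl3, PhNO2–CH2Cl2, 0 °C → 45 °C; then ice/aq. HCl
Reagents that add atoms: none
Why: Friedel–Crafts C-acylation; the two open ring positions of 1 are equivalent by symmetry and the first acyl group deactivates the ring, so a single monoketone should form.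

Step 2
Reactants: 3 1-(2,4,6-trihydroxy-3-methylphenyl)butan-1-one
Product: 4 1-(2,6-dihydroxy-4-methoxy-3-methylphenyl)butan-1-one (aspidinol)
Conditions: Me2SO4 (1.0 equiv), K2CO3 (1.0 equiv), acetone, 0 °C → rt
Reagents that add atoms: dimethyl sulfate (COS(=O)(=O)OC)
Why: Williamson O-methylation under limiting base; the 4-OH, para to the carbonyl, is the most acidic phenol and is not held in the carbonyl hydrogen bond, so it should be methylated in preference to the two ortho phenols.

Step 3
Reactants: 4 1-(2,6-dihydroxy-4-methoxy-3-methylphenyl)butan-1-one; 5 benzyl bromide (first of two equivalents consumed)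
Product: 6 1-[2,6-bis(benzyloxy)-4-methoxy-3-methylphenyl]butan-1-one
Conditions: BnBr (2.5 equiv in all), K2CO3 (3 equiv), n-Bu4NI (cat.), DMF, 60 °C
Reagents that add atoms: benzyl bromide, second equivalent of 5 (BrCc1ccccc1)
Why: twofold Williamson etherification; each of the two remaining phenols, the hydrogen-bonded one included, takes up one molecule of benzyl bromide in DMF, leaving C5 as the only unsubstituted ring carbon.

Step 4
Reactants: 1 2-methylbenzene-1,3,5-triol
Product: 8 2,4,6-trihydroxy-3-methylbenzaldehyde, via aryl iminium chloride 7 (not isolated)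
Conditions: POCl3, DMF, EtOAc, 0 °C → rt; then H2O, 60 °C
Reagents that add atoms: N,N-dimethylformamide (CN(C)C=O); water (O)
Why: Vilsmeier–Haack formylation; the chloroiminium ion attacks one of the two equivalent free positions of the electron-rich triol and hydrolysis of the iminium salt releases the aldehyde, whose carbon becomes the later bridge.

Step 5
Reactants: 8 2,4,6-trihydroxy-3-methylbenzaldehyde
Product: 9 2,6-dihydroxy-4-(methoxymethoxy)-3-methylbenzaldehyde
Conditions: MOMCl (1.05 equiv), i-Pr2NEt, THF, 0 °C
Reagents that add atoms: chloromethyl methyl ether (COCCl)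
Why: selective MOM ether formation; the 4-OH para to the formyl group is the most acidic phenol, while the two ortho phenols are engaged in hydrogen bonding to the aldehyde, so one equivalent of MOMCl should react at O4'.

Step 6
Reactants: 9 2,6-dihydroxy-4-(methoxymethoxy)-3-methylbenzaldehyde; 5 benzyl bromide (first of two equivalents consumed)
Product: 10 2,6-bis(benzyloxy)-4-(methoxymethoxy)-3-methylbenzaldehyde
Conditions: BnBr (2.5 equiv in all), K2CO3 (3 equiv), n-Bu4NI (cat.), DMF, 60 °C
Reagents that add atoms: benzyl bromide, second equivalent of 5 (BrCc1ccccc1)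
Why: twofold Williamson etherification; each of the two phenols flanking the aldehyde takes up one molecule of benzyl bromide, and the MOM acetal is stable to carbonate base.

Step 7
Reactants: 10 2,6-bis(benzyloxy)-4-(methoxymethoxy)-3-methylbenzaldehyde
Product: 11 2,6-bis(benzyloxy)-4-hydroxy-3-methylbenzaldehyde
Conditions: conc. HCl (cat.), MeOH–THF, 50 °C; aqueous work-up
Reagents that add atoms: none
Why: acid-catalysed acetal exchange removes the MOM group; benzyl ethers are inert, and any dimethyl acetal of the aldehyde reverts on aqueous work-up.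

Step 8
Reactants: 11 2,6-bis(benzyloxy)-4-hydroxy-3-methylbenzaldehyde
Product: 12 2,6-bis(benzyloxy)-3-bromo-4-hydroxy-5-methylbenzaldehyde
Conditions: NBS (1.0 equiv), CH2Cl2–MeCN, 0 °C, dark
Reagents that add atoms: N-bromosuccinimide (O=C1CCC(=O)N1Br)
Why: electrophilic aromatic bromination; C5', ortho to the free phenol, is the only unsubstituted ring carbon, so the site of bromination is unambiguous.

Step 9
Reactants: 12 2,6-bis(benzyloxy)-3-bromo-4-hydroxy-5-methylbenzaldehyde
Product: 13 3,5-bis(benzyloxy)-2-bromo-4-(hydroxymethyl)-6-methylphenol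
Conditions: NaBH4, THF–MeOH, 0 °C; aq. NH4Cl
Reagents that add atoms: none
Why: hydride reduction of the aldehyde; the aryl bromide and benzyl ethers are untouched, and the neutral work-up avoids ionising the para-hydroxybenzyl alcohol.

Step 10
Reactants: 13 3,5-bis(benzyloxy)-2-bromo-4-(hydroxymethyl)-6-methylphenol
Product: 14 [3,5-bis(benzyloxy)-2-bromo-6-methyl-4-{[(trimethylsilyl)oxy]methyl}phenoxy]trimethylsilane
Conditions: HMDS, THF, 50 °C; evaporate, use crude
Reagents that add atoms: hexamethyldisilazane (C[Si](C)(C)N[Si](C)(C)C)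
Why: O-silylation with HMDS, one molecule of which delivers both SiMe3 groups; it places the migrating SiMe3 group on O4' and masks the benzylic alcohol toward n-BuLi, with ammonia as the only by-product.

Step 11
Reactants: 14 [3,5-bis(benzyloxy)-2-bromo-6-methyl-4-{[(trimethylsilyl)oxy]methyl}phenoxy]trimethylsilane
Product: 18 3,5-bis(benzyloxy)-4-(hydroxymethyl)-2-methyl-6-(trimethylsilyl)phenyl trifluoromethanesulfonate, via aryllithium 15 (not isolated), via lithium phenoxide 16 (not isolated), via silyl ether triflate 17 (not isolated)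
Conditions: n-BuLi (1.05 equiv), THF, −78 °C → −20 °C; PhNTf2, −78 °C → rt; then AcOH–H2O–THF, 0 °C
Reagents that add atoms: N-phenylbis(trifluoromethanesulfonimide) (O=S(=O)(N(c1ccccc1)S(=O)(=O)C(F)(F)F)C(F)(F)F)
Why: bromine–lithium exchange followed by 1,3 O-to-C silyl migration (retro-Brook rearrangement) from the only neighbouring silyloxy group puts SiMe3 on C5' and frees the C4' phenoxide, which PhNTf2 triflates without touching the benzylic silyl ether; dilute acetic acid then cleaves only that primary O–SiMe3 bond.

Step 12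
Reactants: 6 1-[2,6-bis(benzyloxy)-4-methoxy-3-methylphenyl]butan-1-one (1.5 equiv); 18 3,5-bis(benzyloxy)-4-(hydroxymethyl)-2-methyl-6-(trimethylsilyl)phenyl trifluoromethanesulfonate
Product: 19 3,5-bis(benzyloxy)-4-{[2,4-bis(benzyloxy)-3-butanoyl-6-methoxy-5-methylphenyl]methyl}-6-methyl-2-(trimethylsilyl)phenyl trifluoromethanesulfonate
Conditions: Sc(OTf)3 (10 mol%), 4 Å MS, CH2Cl2–(CF3)2CHOH, 0 °C → rt
Reagents that add atoms: none
Why: dehydrative Friedel–Crafts benzylation; the benzylic cation of 18 is stabilised by its two ortho benzyloxy groups and should be captured by C5 of 6, the only unsubstituted carbon of the trialkoxy ring and ortho or para to all three oxygens, while the ortho triflate deactivates the C5'–Si bond toward protodesilylation.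

Step 13
Reactants: 19 3,5-bis(benzyloxy)-4-{[2,4-bis(benzyloxy)-3-butanoyl-6-methoxy-5-methylphenyl]methyl}-6-methyl-2-(trimethylsilyl)phenyl trifluoromethanesulfonate; 20 caesium acetate
Product: 22 1-{3-[(5-acetyl-2,6-bis(benzyloxy)-4-hydroxy-3-methylphenyl)methyl]-2,6-bis(benzyloxy)-4-methoxy-5-methylphenyl}butan-1-one, via aryne 21 (not isolated)
Conditions: CsF (3 equiv), CsOAc (3 equiv), dry THF, 125 °C, sealed tube; then 1 M HCl, 0 °C
Reagents that add atoms: none
Why: Fluoride attacks silicon and triflate leaves from C4', giving the C4'–C5' aryne 21; the benzyloxy group on C6' polarises the strained triple bond so that negative charge is best carried on C5', and acetate therefore adds through oxygen at C4', the terminus away from that group (the C3' methyl is a small neighbour). The C5' aryl anion then attacks the carbonyl of the neighbouring acetate ester and the four-membered alkoxide opens to the C4' phenoxide and the C5' methyl ketone, so C5'–C(=O)CH3 and C4'–O are formed in one operation. The closest known reaction type is the insertion of arynes from ortho-silylaryl triflates into the C–O bond of carboxylic acids with CsF in hot THF, which gives ortho-hydroxyaryl ketones. No ring is closed and no stereocentre is created. The step needs O-attack at C4' rather than C5' and acyl transfer faster than protonation of the aryl anion: the first is secured by the C6' benzyloxy group, the second by dry CsOAc in place of the free acid and by having every phenol benzylated, while the ring A ketone is shielded between two benzyloxy groups.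

Step 14
Reactants: 22 1-{3-[(5-acetyl-2,6-bis(benzyloxy)-4-hydroxy-3-methylphenyl)methyl]-2,6-bis(benzyloxy)-4-methoxy-5-methylphenyl}butan-1-one
Product: 23 1-{3-[(3-acetyl-2,4,6-trihydroxy-5-methylphenyl)methyl]-2,6-dihydroxy-4-methoxy-5-methylphenyl}butan-1-one (CNP0258463.0)
Conditions: H2 (1 atm), Pd/C (10 wt% Pd), EtOAc–MeOH, rt
Reagents that add atoms: none
Why: catalytic hydrogenolysis of the four aryl benzyl ethers; the hydrogen-bonded aryl ketones, the methyl ether and the diarylmethane are expected to survive if the reaction is stopped at full debenzylation.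

**Compound list**

1 | 2-methylbenzene-1,3,5-triol (2-methylphloroglucinol) | Cc1c(O)cc(O)cc1O | starting material
2 | butanoyl chloride | CCCC(=O)Cl | starting material
3 | 1-(2,4,6-trihydroxy-3-methylphenyl)butan-1-one | CCCC(=O)c1c(O)cc(O)c(C)c1O | intermediate
4 | 1-(2,6-dihydroxy-4-methoxy-3-methylphenyl)butan-1-one (aspidinol) | CCCC(=O)c1c(O)cc(OC)c(C)c1O | intermediate
5 | benzyl bromide | BrCc1ccccc1 | starting material
6 | 1-[2,6-bis(benzyloxy)-4-methoxy-3-methylphenyl]butan-1-one | CCCC(=O)c1c(OCc2ccccc2)cc(OC)c(C)c1OCc1ccccc1 | intermediate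
7 | N-methyl-N-[(2,4,6-trihydroxy-3-methylphenyl)methylidene]methanaminium chloride (aryl iminium chloride, not isolated) | C[N+](C)=Cc1c(O)cc(O)c(C)c1O.[Cl-] | intermediate
8 | 2,4,6-trihydroxy-3-methylbenzaldehyde | O=Cc1c(O)cc(O)c(C)c1O | intermediate
9 | 2,6-dihydroxy-4-(methoxymethoxy)-3-methylbenzaldehyde | O=Cc1c(O)cc(OCOC)c(C)c1O | intermediate
10 | 2,6-bis(benzyloxy)-4-(methoxymethoxy)-3-methylbenzaldehyde | O=Cc1c(OCc2ccccc2)cc(OCOC)c(C)c1OCc1ccccc1 | intermediate
11 | 2,6-bis(benzyloxy)-4-hydroxy-3-methylbenzaldehyde | O=Cc1c(OCc2ccccc2)cc(O)c(C)c1OCc1ccccc1 | intermediate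
12 | 2,6-bis(benzyloxy)-3-bromo-4-hydroxy-5-methylbenzaldehyde | O=Cc1c(OCc2ccccc2)c(Br)c(O)c(C)c1OCc1ccccc1 | intermediate
13 | 3,5-bis(benzyloxy)-2-bromo-4-(hydroxymethyl)-6-methylphenol | OCc1c(OCc2ccccc2)c(Br)c(O)c(C)c1OCc1ccccc1 | intermediate
14 | [3,5-bis(benzyloxy)-2-bromo-6-methyl-4-{[(trimethylsilyl)oxy]methyl}phenoxy]trimethylsilane | C[Si](C)(C)OCc1c(OCc2ccccc2)c(Br)c(O[Si](C)(C)C)c(C)c1OCc1ccccc1 | intermediate
15 | {4,6-bis(benzyloxy)-3-methyl-2-[(trimethylsilyl)oxy]-5-{[(trimethylsilyl)oxy]methyl}phenyl}lithium (aryllithium, not isolated) | C[Si](C)(C)OCc1c(OCc2ccccc2)c([Li])c(O[Si](C)(C)C)c(C)c1OCc1ccccc1 | intermediate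
16 | lithium 3,5-bis(benzyloxy)-2-methyl-6-(trimethylsilyl)-4-{[(trimethylsilyl)oxy]methyl}phenolate (lithium phenoxide, not isolated) | C[Si](C)(C)OCc1c(OCc2ccccc2)c([Si](C)(C)C)c([O-])c(C)c1OCc1ccccc1.[Li+] | intermediate
17 | 3,5-bis(benzyloxy)-2-methyl-6-(trimethylsilyl)-4-{[(trimethylsilyl)oxy]methyl}phenyl trifluoromethanesulfonate (silyl ether triflate, not isolated) | C[Si](C)(C)OCc1c(OCc2ccccc2)c([Si](C)(C)C)c(OS(=O)(=O)C(F)(F)F)c(C)c1OCc1ccccc1 | intermediate
18 | 3,5-bis(benzyloxy)-4-(hydroxymethyl)-2-methyl-6-(trimethylsilyl)phenyl trifluoromethanesulfonate | OCc1c(OCc2ccccc2)c([Si](C)(C)C)c(OS(=O)(=O)C(F)(F)F)c(C)c1OCc1ccccc1 | intermediate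
19 | 3,5-bis(benzyloxy)-4-{[2,4-bis(benzyloxy)-3-butanoyl-6-methoxy-5-methylphenyl]methyl}-6-methyl-2-(trimethylsilyl)phenyl trifluoromethanesulfonate | CCCC(=O)c1c(OCc2ccccc2)c(C)c(OC)c(Cc2c(OCc3ccccc3)c(C)c(OS(=O)(=O)C(F)(F)F)c([Si](C)(C)C)c2OCc2ccccc2)c1OCc1ccccc1 | intermediate
20 | caesium acetate (caesium salt of acetic acid) | CC(=O)[O-].[Cs+] | starting material
21 | 1-{2,6-bis(benzyloxy)-3-[(2,6-bis(benzyloxy)-3-methyl-4,5-didehydrophenyl)methyl]-4-methoxy-5-methylphenyl}butan-1-one (C4'–C5' aryne, not isolated) | CCCC(=O)c1c(OCc2ccccc2)c(C)c(OC)c(CC2=C(OCc3ccccc3)C#CC(C)=C2OCc2ccccc2)c1OCc1ccccc1 | intermediate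
22 | 1-{3-[(5-acetyl-2,6-bis(benzyloxy)-4-hydroxy-3-methylphenyl)methyl]-2,6-bis(benzyloxy)-4-methoxy-5-methylphenyl}butan-1-one | CCCC(=O)c1c(OCc2ccccc2)c(C)c(OC)c(Cc2c(OCc3ccccc3)c(C)c(O)c(C(C)=O)c2OCc2ccccc2)c1OCc1ccccc1 | intermediate
23 | 1-{3-[(3-acetyl-2,4,6-trihydroxy-5-methylphenyl)methyl]-2,6-dihydroxy-4-methoxy-5-methylphenyl}butan-1-one (CNP0258463.0) | CCCC(=O)c1c(O)c(C)c(OC)c(Cc2c(O)c(C)c(O)c(C(C)=O)c2O)c1O | target

**Step count**

Total: 14 steps. Longest linear sequence: 11 steps (steps 4–14, from 1 through 8–14, 18, 19 and 22 to 23).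

**Steps most likely to fail**

Step 13 (aryne insertion). The C5' aryl anion may be protonated before it reaches the ester carbonyl, so that only O-arylation of acetate results. Acetate may also add at the wrong aryne terminus, or the hexasubstituted aryne may be consumed by the product phenoxide or by the enolate of the ring A ketone. The fallback accepts O-arylation and moves the acyl group afterwards. It sets out from 19: CsF and acetic acid in MeCN at rt should give, by the known O–H insertion of arynes into carboxylic acids, 3,5-bis(benzyloxy)-4-{[2,4-bis(benzyloxy)-3-butanoyl-6-methoxy-5-methylphenyl]methyl}-2-methylphenyl acetate F1, with hydrogen on C5'. Hydrogenolysis over Pd/C then gives 4-[(3-butanoyl-2,4-dihydroxy-6-methoxy-5-methylphenyl)methyl]-3,5-dihydroxy-2-methylphenyl acetate F2. A Fries rearrangement with BF3·OEt2 at 60 °C should shift the acetyl group from O4' to C5', the only unsubstituted ring carbon of the molecule. The fallback comes back to the route at the target 23.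

Step 12 (Friedel–Crafts coupling). Ionisation of the hindered benzylic alcohol may be slow, so that acid-induced loss of the C5' silyl group, or cyclisation of the cation onto a neighbouring benzyl ring, competes with attack by the congested C5 of 6. The fallback uses the far more nucleophilic free phloroglucinol and moves the benzylation behind the coupling. It sets out from 4 and 18: in (CF3)2CHOH at rt with no more than a trace of TsOH, C5 of 4 should take up the benzylic cation to give 3,5-bis(benzyloxy)-4-[(3-butanoyl-2,4-dihydroxy-6-methoxy-5-methylphenyl)methyl]-6-methyl-2-(trimethylsilyl)phenyl trifluoromethanesulfonate F3. Benzylation of its two ring A phenols with 5 (2.5 equiv, one molecule per phenol) and K2CO3 in acetone at 40 °C should follow; ring B then carries no free phenol next to silicon. The fallback comes back at 19.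

Step 2 (mono-O-methylation). Site selectivity among the three phenols may be poor, with methylation of an ortho phenol or double methylation. The fallback builds ring A from the already differentiated aldehyde of the ring B branch. It sets out from 11: MeI and K2CO3 in DMF should give 2,6-bis(benzyloxy)-4-methoxy-3-methylbenzaldehyde F4. Addition of n-PrMgCl in THF at 0 °C should give racemic 1-[2,6-bis(benzyloxy)-4-methoxy-3-methylphenyl]butan-1-ol F5, and Dess–Martin oxidation should give the ketone. The fallback comes back at 6 and replaces steps 1–3.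

**Further compounds**

F1 | step 13 | 3,5-bis(benzyloxy)-4-{[2,4-bis(benzyloxy)-3-butanoyl-6-methoxy-5-methylphenyl]methyl}-2-methylphenyl acetate | CCCC(=O)c1c(OCc2ccccc2)c(C)c(OC)c(Cc2c(OCc3ccccc3)c(C)c(OC(C)=O)cc2OCc2ccccc2)c1OCc1ccccc1
F2 | step 13 | 4-[(3-butanoyl-2,4-dihydroxy-6-methoxy-5-methylphenyl)methyl]-3,5-dihydroxy-2-methylphenyl acetate | CCCC(=O)c1c(O)c(C)c(OC)c(Cc2c(O)c(C)c(OC(C)=O)cc2O)c1O
F3 | step 12 | 3,5-bis(benzyloxy)-4-[(3-butanoyl-2,4-dihydroxy-6-methoxy-5-methylphenyl)methyl]-6-methyl-2-(trimethylsilyl)phenyl trifluoromethanesulfonate | CCCC(=O)c1c(O)c(C)c(OC)c(Cc2c(OCc3ccccc3)c(C)c(OS(=O)(=O)C(F)(F)F)c([Si](C)(C)C)c2OCc2ccccc2)c1O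
F4 | step 2 | 2,6-bis(benzyloxy)-4-methoxy-3-methylbenzaldehyde | O=Cc1c(OCc2ccccc2)cc(OC)c(C)c1OCc1ccccc1
F5 | step 2 | 1-[2,6-bis(benzyloxy)-4-methoxy-3-methylphenyl]butan-1-ol (racemic) | CCCC(O)c1c(OCc2ccccc2)cc(OC)c(C)c1OCc1ccccc1
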